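**Retrosynthetic overview**
1. Bonannione A ⇐ tris-MOM flavanone 14 (global deprotection) ⇐ one-carbon ring enlargement of the cyclopropane-fused 2,3-dihydrobenzofuran 12/13: the six-membered ring C (O1–C2–C3–C4–C4a–C8a) is made from a five-membered O1–C2–C4–C4a–C8a ring by opening the C2–C4 bond of a fused cyclopropanol, with C3 as the bridging CH2.
2. Enabling feature: in ring C the aryl-ketone carbon C4 and the benzylic, O1-bearing stereocenter C2 are 1,3-related through the C3 methylene, so ring C is the open homoenolate form of a cyclopropanol; the alkoxide on C4 drives the opening and invertive protonation at C2 carries the cyclopropane chirality into the (2S) center.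
3. 12 ⇐ geranyl bromide 11 + aryl iodide 10 (C6 is fixed by iodination ortho to the one free, chelated OH of benzoate 5, before any heterocycle exists) ⇐ asymmetric Simmons–Smith cyclopropanation of 3-silyloxybenzofuran 9.
4. 9 ⇐ carbanion cyclisation of O-benzyl salicylate 7 ⇐ methyl 2,4,6-trihydroxybenzoate 1 + 4-hydroxybenzyl alcohol 3.
5. Ring order: rings A and B are bought as arenes; furan ring (step 6), cyclopropane (step 7), ring C by expansion (step 9).

Key step: step 9

Remark on the chemistry: the ring opening in step 9 is assumed to take the invertive course (protonation anti to the departing carbonyl carbon) known for base-mediated openings of 2-arylcyclopropanols in protic solvents, and 10 is drawn accordingly; the facial sense of the dipeptide-controlled carbenoid on this substrate cannot be predicted, so the ligand is used as whichever enantiomer delivers the drawn configuration.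

**Route**

Step 1
Reactants: 1 methyl 2,4,6-trihydroxybenzoate
Product: 2 methyl 2,6-dihydroxy-4-(methoxymethoxy)benzoate
Conditions: MOMCl (1.05 equiv), i-Pr2NEt, CH2Cl2, 0 °C
Reagents that add atoms: chloromethyl methyl ether (MOMCl), COCCl
Why: Williamson-type MOM protection; the 4-OH is the most acidic hydroxyl and the only one not hydrogen-bonded to the ester, so one equivalent of MOMCl should etherify it selectively.

Step 2
Reactants: 3 4-hydroxybenzyl alcohol
Product: 4 [4-(methoxymethoxy)phenyl]methanol
Conditions: MOMCl (1.0 equiv), K2CO3, acetone, 0 °C → rt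
Reagents that add atoms: chloromethyl methyl ether (MOMCl), COCCl
Why: Phenoxide-selective Williamson alkylation; K2CO3 deprotonates the phenol but not the benzylic alcohol, so only the phenol should be protected.

Step 3
Reactants: 2 methyl 2,6-dihydroxy-4-(methoxymethoxy)benzoate; 4 [4-(methoxymethoxy)phenyl]methanol
Product: 5 methyl 2-hydroxy-4-(methoxymethoxy)-6-{[4-(methoxymethoxy)phenyl]methoxy}benzoate
Conditions: PPh3, DIAD, THF, 0 °C → rt
Reagents that add atoms: none
Why: Mitsunobu etherification of a salicylate-type phenol with a primary benzylic alcohol; the two hydroxyls of 2 are equivalent by symmetry, so mono-alkylation gives one regioisomer and defines which oxygen becomes the ring oxygen O1.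

Step 4
Reactants: 5 methyl 2-hydroxy-4-(methoxymethoxy)-6-{[4-(methoxymethoxy)phenyl]methoxy}benzoate
Product: 6 methyl 2-hydroxy-3-iodo-4-(methoxymethoxy)-6-{[4-(methoxymethoxy)phenyl]methoxy}benzoate
Conditions: BnMe3N·ICl2 (1.05 equiv), CaCO3, CH2Cl2–MeOH (5:2), rt
Reagents that add atoms: benzyltrimethylammonium dichloroiodate, C[N+](C)(C)Cc1ccccc1.Cl[I-]Cl
Why: Electrophilic aromatic iodination with a dichloroiodate salt, which on 2-hydroxy-4,6-dialkoxyaryl carbonyl compounds is expected to go ortho to the free, chelated hydroxyl, so iodine should enter between OH and OMOM (the future C6) and not at the position flanked by the two ethers (the future C8); CaCO3 buffers the HCl so the MOM ethers survive.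

Step 5
Reactants: 6 methyl 2-hydroxy-3-iodo-4-(methoxymethoxy)-6-{[4-(methoxymethoxy)phenyl]methoxy}benzoate
Product: 7 methyl 3-iodo-2,4-bis(methoxymethoxy)-6-{[4-(methoxymethoxy)phenyl]methoxy}benzoate
Conditions: NaH, DMF, 0 °C; then MOMCl, 0 °C → rt
Reagents that add atoms: chloromethyl methyl ether (MOMCl), COCCl
Why: Williamson MOM protection of the hindered, chelated phenol through its sodium phenoxide, which removes the last acidic OH before the carbanion chemistry of step 6.

Step 6
Reactants: 7 methyl 3-iodo-2,4-bis(methoxymethoxy)-6-{[4-(methoxymethoxy)phenyl]methoxy}benzoate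
Product: 9 5-iodo-4,6-bis(methoxymethoxy)-2-[4-(methoxymethoxy)phenyl]-3-[(trimethylsilyl)oxy]-1-benzofuran, via lithium benzofuran-3-olate 8 (not isolated)
Conditions: LiN(i-Pr)2 (2.5 equiv), THF, −78 → 0 °C; then Me3SiCl (3 equiv), −78 °C → rt
Reagents that add atoms: chlorotrimethylsilane, C[Si](C)(C)Cl
Why: Carbanion-mediated (Dieckmann-type) cyclisation: ester-assisted lithiation of the ArO–CH2–Ar position, 5-exo-trig attack on the ester and loss of methoxide should give the benzofuran-3(2H)-one, which the second equivalent of amide converts into the aromatic 3-oxidobenzofuran 8 that is trapped on oxygen by Me3SiCl (enolate O-silylation).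

Step 7
Reactants: 9 5-iodo-4,6-bis(methoxymethoxy)-2-[4-(methoxymethoxy)phenyl]-3-[(trimethylsilyl)oxy]-1-benzofuran
Product: 10 (1aR,6bR)-5-iodo-4,6-bis(methoxymethoxy)-1a-[4-(methoxymethoxy)phenyl]-6b-[(trimethylsilyl)oxy]-1a,6b-dihydro-1H-cyclopropa[b][1]benzofuran
Conditions: Et2Zn (2.5 equiv), CH2I2 (2.5 equiv), the appropriate N-Boc-Val-Pro-OMe enantiomer (1.25 equiv, both residues of like configuration), CH2Cl2, −40 → 0 °C
Reagents that add atoms: diiodomethane, ICI
Why: Asymmetric Simmons–Smith (Furukawa-type) cyclopropanation of a silyl enol ether with a dipeptide-ligated iodomethylzinc carbenoid: concerted syn addition of CH2 to the C2=C3 bond creates C1a and C6b together (cis fusion is the only possibility) and the chiral ligand selects the enantioface; the aryl iodide and MOM ethers are inert, and no other alkene is present because the geranyl group is introduced only afterwards.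

Step 8
Reactants: 10 (1aR,6bR)-5-iodo-4,6-bis(methoxymethoxy)-1a-[4-(methoxymethoxy)phenyl]-6b-[(trimethylsilyl)oxy]-1a,6b-dihydro-1H-cyclopropa[b][1]benzofuran; 11 geranyl bromide
Product: 12 (1aR,6bR)-5-[(2E)-3,7-dimethylocta-2,6-dien-1-yl]-4,6-bis(methoxymethoxy)-1a-[4-(methoxymethoxy)phenyl]-6b-[(trimethylsilyl)oxy]-1a,6b-dihydro-1H-cyclopropa[b][1]benzofuran
Conditions: n-BuLi (1.05 equiv), THF, −78 °C; CuBr·SMe2 (0.2 equiv); then 11, −78 → −20 °C
Reagents that add atoms: none
Why: Iodine–lithium exchange followed by copper-catalysed SN2 allylation of the MOM-chelated aryllithium with geranyl bromide should deliver the linear (E)-geranyl group at the carbon fixed in step 4; the cyclopropane stereocenters are not touched.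

Step 9
Reactants: 12 (1aR,6bR)-5-[(2E)-3,7-dimethylocta-2,6-dien-1-yl]-4,6-bis(methoxymethoxy)-1a-[4-(methoxymethoxy)phenyl]-6b-[(trimethylsilyl)oxy]-1a,6b-dihydro-1H-cyclopropa[b][1]benzofuran
Product: 14 (2S)-6-[(2E)-3,7-dimethylocta-2,6-dien-1-yl]-5,7-bis(methoxymethoxy)-2-[4-(methoxymethoxy)phenyl]-2,3-dihydro-4H-chromen-4-one, via cyclopropanol 13 (not isolated)
Conditions: K2CO3 (0.3 equiv), MeOH–THF (4:1), −10 → 10 °C; then AcOH
Reagents that add atoms: none
Why: Proposed new method: methanolysis of the silyl ether should free cyclopropanol 13, whose alkoxide pushes open the strained C1a–C6b bond shared by the three- and five-membered rings as a homoenolate while methanol protonates C1a on the face anti to the departing carbonyl carbon, so that C6b becomes the C4 ketone, the bridging CH2 becomes C3 and the former O2–C1a–C6b–C6a–C2a furan ring becomes the six-membered ring C. The closest known reaction type is the base-mediated ring opening of 2-arylcyclopropanols to β-aryl ketones, which cleaves toward the benzylic carbon and proceeds with inversion at the protonated carbon in protic media; it has not been used on a ring-fused, α-oxygenated benzylic cyclopropanol as a stereospecific one-carbon ring enlargement. No ring is closed by a new bond: ring C arises by scission of the fusion bond of the bicyclo[3.1.0] unit (ring expansion from five to six members). The C2 stereocenter is set by chirality transfer from C1a of the cyclopropane (fixed in step 7), (1aR) leading to (2S) through invertive C-protonation. The step needs cleavage of the internal C1a–C6b bond rather than the external C1–C6b bond, which is secured because only C1a is benzylic and carries the ring oxygen, and it needs the flavanone to escape retro-oxa-Michael racemisation, for which all phenols are masked and only catalytic carbonate at low temperature with an acetic acid quench is used.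

Step 10
Reactants: 14 (2S)-6-[(2E)-3,7-dimethylocta-2,6-dien-1-yl]-5,7-bis(methoxymethoxy)-2-[4-(methoxymethoxy)phenyl]-2,3-dihydro-4H-chromen-4-one
Product: 15 bonannione A, (2S)-6-[(2E)-3,7-dimethylocta-2,6-dien-1-yl]-5,7-dihydroxy-2-(4-hydroxyphenyl)-2,3-dihydro-4H-chromen-4-one
Conditions: HCl (3 M aq.), MeOH, 45 °C
Reagents that add atoms: none
Why: Acid-catalysed acetal exchange (MOM cleavage) in methanol, the usual end game for prenylated flavanones; C2 should not epimerise under mild acid and the trisubstituted alkenes should tolerate dilute HCl at this temperature.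

**Compound list**
1 | methyl 2,4,6-trihydroxybenzoate | COC(=O)c1c(O)cc(O)cc1O | starting material
2 | methyl 2,6-dihydroxy-4-(methoxymethoxy)benzoate | COC(=O)c1c(O)cc(OCOC)cc1O | intermediate
3 | 4-hydroxybenzyl alcohol | OCc1ccc(O)cc1 | starting material
4 | [4-(methoxymethoxy)phenyl]methanol | COCOc1ccc(CO)cc1 | intermediate
5 | methyl 2-hydroxy-4-(methoxymethoxy)-6-{[4-(methoxymethoxy)phenyl]methoxy}benzoate | COC(=O)c1c(O)cc(OCOC)cc1OCc1ccc(OCOC)cc1 | intermediate
6 | methyl 2-hydroxy-3-iodo-4-(methoxymethoxy)-6-{[4-(methoxymethoxy)phenyl]methoxy}benzoate | COC(=O)c1c(O)c(I)c(OCOC)cc1OCc1ccc(OCOC)cc1 | intermediate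
7 | methyl 3-iodo-2,4-bis(methoxymethoxy)-6-{[4-(methoxymethoxy)phenyl]methoxy}benzoate | COC(=O)c1c(OCOC)c(I)c(OCOC)cc1OCc1ccc(OCOC)cc1 | intermediate
8 | lithium 5-iodo-4,6-bis(methoxymethoxy)-2-[4-(methoxymethoxy)phenyl]-1-benzofuran-3-olate | [Li+].[O-]c1c(-c2ccc(OCOC)cc2)oc2cc(OCOC)c(I)c(OCOC)c12 | intermediate
9 | 5-iodo-4,6-bis(methoxymethoxy)-2-[4-(methoxymethoxy)phenyl]-3-[(trimethylsilyl)oxy]-1-benzofuran | C[Si](C)(C)Oc1c(-c2ccc(OCOC)cc2)oc2cc(OCOC)c(I)c(OCOC)c12 | intermediate
10 | (1aR,6bR)-5-iodo-4,6-bis(methoxymethoxy)-1a-[4-(methoxymethoxy)phenyl]-6b-[(trimethylsilyl)oxy]-1a,6b-dihydro-1H-cyclopropa[b][1]benzofuran (cyclopropane cis-fused on the former C2–C3 bond; aryl and OSiMe3 on the face opposite the CH2 bridge) | Ic1c(OCOC)cc2c(c1OCOC)[C@]3(O[Si](C)(C)C)C[C@]3(c1ccc(OCOC)cc1)O2 | intermediate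
11 | geranyl bromide, (2E)-1-bromo-3,7-dimethylocta-2,6-diene | CC(C)=CCC/C(C)=C/CBr | starting material
12 | (1aR,6bR)-5-[(2E)-3,7-dimethylocta-2,6-dien-1-yl]-4,6-bis(methoxymethoxy)-1a-[4-(methoxymethoxy)phenyl]-6b-[(trimethylsilyl)oxy]-1a,6b-dihydro-1H-cyclopropa[b][1]benzofuran | CC(C)=CCC/C(C)=C/Cc1c(OCOC)cc2c(c1OCOC)[C@]3(O[Si](C)(C)C)C[C@]3(c1ccc(OCOC)cc1)O2 | intermediate
13 | (1aR,6bR)-5-[(2E)-3,7-dimethylocta-2,6-dien-1-yl]-4,6-bis(methoxymethoxy)-1a-[4-(methoxymethoxy)phenyl]-1,1a-dihydro-6bH-cyclopropa[b][1]benzofuran-6b-ol | CC(C)=CCC/C(C)=C/Cc1c(OCOC)cc2c(c1OCOC)[C@]3(O)C[C@]3(c1ccc(OCOC)cc1)O2 | intermediate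
14 | (2S)-6-[(2E)-3,7-dimethylocta-2,6-dien-1-yl]-5,7-bis(methoxymethoxy)-2-[4-(methoxymethoxy)phenyl]-2,3-dihydro-4H-chromen-4-one | CC(C)=CCC/C(C)=C/Cc1c(OCOC)cc2c(c1OCOC)C(=O)C[C@@H](c1ccc(OCOC)cc1)O2 | intermediate
15 | bonannione A, (2S)-6-[(2E)-3,7-dimethylocta-2,6-dien-1-yl]-5,7-dihydroxy-2-(4-hydroxyphenyl)-2,3-dihydro-4H-chromen-4-one | CC(C)=CCC/C(C)=C/Cc1c(O)cc2c(c1O)C(=O)C[C@@H](c1ccc(O)cc1)O2 | target

**Summary**
Total step count: 10. Longest linear sequence: 9 steps (1 → 15 through steps 1 and 3–10); step 2 is a one-step side branch.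

**Steps most likely to fail**

Step 9 (Proposed new method). What may go wrong is partial loss of configuration: a benzylic carbanion with a finite lifetime would be protonated on both faces, and the product could racemise by base-induced retro-oxa-Michael opening and re-closure. The fallback sets out from 12 and comes back at 14, using only known chemistry. Compound 12 is opened without regard to stereochemistry (K2CO3, MeOH, rt, to full conversion) to give the flavanone of low optical purity, handled as racemic 6-geranyl-5,7-bis(methoxymethoxy)-2-[4-(methoxymethoxy)phenyl]chroman-4-one F1. Kinetic resolution by asymmetric transfer hydrogenation (RuCl[(R,R)-TsDPEN](p-cymene) or its antipode, whichever reduces the (2R)-ketone faster; HCO2H–Et3N, EtOAc, rt, stopped near 55% conversion) should convert the (2R)-enantiomer into the cis-(2R,4R)-flavan-4-ol F2 and leave (2S)-14, which is separated by chromatography.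

Step 7. What may go wrong is poor facial discrimination, or slow carbene transfer, at a tetrasubstituted enol ether that is flanked by a MOM ether and carries several zinc-coordinating oxygens. The fallback sets out from 9 and comes back at 10. Achiral Furukawa cyclopropanation (Et2Zn, CH2I2, CF3CO2H, CH2Cl2, 0 °C) should give the racemic 5-iodo-6b-(trimethylsilyloxy)cyclopropa[b]benzofuran F3, which is resolved by preparative chromatography on a chiral stationary phase (supercritical CO2/i-PrOH) into 10 and its (1aS,6bS) enantiomer F4; stereocontrol then rests on separation instead of on the carbenoid.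

Step 6. What may go wrong is slow benzylic deprotonation of the electron-rich ArO–CH2–Ar unit, with [1,2]-Wittig rearrangement or ring metalation next to iodine competing. The fallback sets out from 2 and comes back at 9, replacing the weakly acidic benzylic C–H by an ester-activated one.
- Commercial methyl 4-hydroxymandelate is MOM-protected at the phenol (MOMCl, K2CO3, acetone) to methyl 2-hydroxy-2-[4-(methoxymethoxy)phenyl]acetate F5.
- Mitsunobu coupling of F5 with 2 (PPh3, DIAD, THF) gives methyl 2-hydroxy-6-{2-methoxy-1-[4-(methoxymethoxy)phenyl]-2-oxoethoxy}-4-(methoxymethoxy)benzoate F6.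
- Iodination as in step 4 gives the 3-iodo phenol F7, and MOM protection as in step 5 gives the fully protected iodo diester F8.
- NaH in THF deprotonates the ester-activated C–H, and Dieckmann condensation gives methyl 5-iodo-4,6-bis(methoxymethoxy)-2-[4-(methoxymethoxy)phenyl]-3-oxo-2,3-dihydro-1-benzofuran-2-carboxylate F9.
- Krapcho demethoxycarbonylation (LiCl, wet DMSO, 120 °C) gives 5-iodo-4,6-bis(methoxymethoxy)-2-[4-(methoxymethoxy)phenyl]-1-benzofuran-3(2H)-one F10, which is O-silylated (Me3SiCl, Et3N, DMF) to 9.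

Further compounds
F1 | step 9 | racemic 6-[(2E)-3,7-dimethylocta-2,6-dien-1-yl]-5,7-bis(methoxymethoxy)-2-[4-(methoxymethoxy)phenyl]-2,3-dihydro-4H-chromen-4-one | CC(C)=CCC/C(C)=C/Cc1c(OCOC)cc2c(c1OCOC)C(=O)CC(c1ccc(OCOC)cc1)O2
F2 | step 9 | (2R,4R)-6-[(2E)-3,7-dimethylocta-2,6-dien-1-yl]-5,7-bis(methoxymethoxy)-2-[4-(methoxymethoxy)phenyl]-3,4-dihydro-2H-chromen-4-ol | CC(C)=CCC/C(C)=C/Cc1c(OCOC)cc2c(c1OCOC)[C@H](O)C[C@H](c1ccc(OCOC)cc1)O2
F3 | step 7 | racemic cis-fused 5-iodo-4,6-bis(methoxymethoxy)-1a-[4-(methoxymethoxy)phenyl]-6b-[(trimethylsilyl)oxy]-1a,6b-dihydro-1H-cyclopropa[b][1]benzofuran | Ic1c(OCOC)cc2c(c1OCOC)C3(O[Si](C)(C)C)CC3(c1ccc(OCOC)cc1)O2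
F4 | step 7 | (1aS,6bS)-5-iodo-4,6-bis(methoxymethoxy)-1a-[4-(methoxymethoxy)phenyl]-6b-[(trimethylsilyl)oxy]-1a,6b-dihydro-1H-cyclopropa[b][1]benzofuran | Ic1c(OCOC)cc2c(c1OCOC)[C@@]3(O[Si](C)(C)C)C[C@@]3(c1ccc(OCOC)cc1)O2
F5 | step 6 | methyl 2-hydroxy-2-[4-(methoxymethoxy)phenyl]acetate (racemic) | COC(=O)C(O)c1ccc(OCOC)cc1
F6 | step 6 | methyl 2-hydroxy-6-{2-methoxy-1-[4-(methoxymethoxy)phenyl]-2-oxoethoxy}-4-(methoxymethoxy)benzoate (racemic) | COC(=O)c1c(O)cc(OCOC)cc1OC(C(=O)OC)c1ccc(OCOC)cc1
F7 | step 6 | methyl 2-hydroxy-3-iodo-6-{2-methoxy-1-[4-(methoxymethoxy)phenyl]-2-oxoethoxy}-4-(methoxymethoxy)benzoate (racemic) | COC(=O)c1c(O)c(I)c(OCOC)cc1OC(C(=O)OC)c1ccc(OCOC)cc1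
F8 | step 6 | methyl 3-iodo-6-{2-methoxy-1-[4-(methoxymethoxy)phenyl]-2-oxoethoxy}-2,4-bis(methoxymethoxy)benzoate (racemic) | COC(=O)c1c(OCOC)c(I)c(OCOC)cc1OC(C(=O)OC)c1ccc(OCOC)cc1
F9 | step 6 | methyl 5-iodo-4,6-bis(methoxymethoxy)-2-[4-(methoxymethoxy)phenyl]-3-oxo-2,3-dihydro-1-benzofuran-2-carboxylate (racemic) | COC(=O)C1(c2ccc(OCOC)cc2)Oc2cc(OCOC)c(I)c(OCOC)c2C1=O
F10 | step 6 | 5-iodo-4,6-bis(methoxymethoxy)-2-[4-(methoxymethoxy)phenyl]-1-benzofuran-3(2H)-one (racemic) | O=C1C(c2ccc(OCOC)cc2)Oc2cc(OCOC)c(I)c(OCOC)c21
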